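**Plan**
1. Retrosynthesis: the enal C=C is cut first (Wittig, back to the 6-carbaldehyde), then O4–C4a of the dioxane ring (copper-catalysed aryl ether closure of a threo bromo carbinol), then C3–aryl (aryl Grignard on a Weinreb amide, ketone then reduced) and O1–C2 (Mitsunobu). This leaves (R)-glycerate, 3-bromo-4-hydroxybenzaldehyde and 4-bromo-2,6-dimethoxyphenol.
2. Enabling feature: with the dioxane ring numbered O1–C2(CH2OH)–C3(aryl)–O4 and C4a/C8a the ring A carbons, O4–C4a lies meta to the C6 side chain, so nothing activates it for nucleophilic aromatic substitution. C4a is, however, ortho to C8a–O1, so a bromide at C4a and the C3 alkoxide of an O1-tethered chain can be joined by copper to close the six-membered ring.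
3. Forward order: O1–C2 ether, then the C3–aryl bond, then the C3 carbinol, then the only new ring (dioxane, by O4–C4a), then deprotection and two-carbon extension of the aldehyde.
4. Stereochemistry: C2 comes from methyl (R)-glycerate by Mitsunobu inversion. C3 is set by Felkin–Anh reduction of the α-aryloxy ketone (threo) and is retained in the ring closure, giving the trans (2S,3S) ring.

Key step: step 9

Remark on the chemistry: the primary oxygen is carried as a triisopropylsilyl ether, because a smaller silyl group could move to the neighbouring alkoxide under the basic ring closure and open the way to the isomeric ring. Locants follow 2,3-dihydro-1,4-benzodioxine; ring A is the benzo ring.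

**Route**

Step 1
Reactants: 1 methyl (4R)-2,2-dimethyl-1,3-dioxolane-4-carboxylate
Product: 2 methyl (2R)-2,3-dihydroxypropanoate
Conditions: Dowex 50W-X8 (H+ form), MeOH, rt
Reagents that add atoms: none
Why: Acid-catalysed transacetalisation (acetonide methanolysis) passes the isopropylidene group to methanol without touching the C2 stereocentre, and the methyl ester is degenerate toward methanolysis.

Step 2
Reactants: 2 methyl (2R)-2,3-dihydroxypropanoate
Product: 3 methyl (2R)-2-hydroxy-3-[(triisopropylsilyl)oxy]propanoate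
Conditions: i-Pr3SiCl, imidazole, DMF, 0 °C to rt
Reagents that add atoms: chlorotri(propan-2-yl)silane (TIPSCl), CC(C)[Si](Cl)(C(C)C)C(C)C
Why: Silyl ether formation with the bulky chlorosilane should be selective for the primary hydroxyl over the hindered, less nucleophilic α-hydroxy ester oxygen, leaving C2–OH free.

Step 3
Reactants: 3 methyl (2R)-2-hydroxy-3-[(triisopropylsilyl)oxy]propanoate; 4 3-bromo-4-hydroxybenzaldehyde
Product: 5 methyl (2S)-2-(2-bromo-4-formylphenoxy)-3-[(triisopropylsilyl)oxy]propanoate
Conditions: PPh3, DIAD, THF, 0 °C to rt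
Reagents that add atoms: none
Why: In this Mitsunobu reaction the acidic bromophenol protonates the betaine and its phenoxide displaces the oxyphosphonium group at C2 by SN2, so the (R) carbinol should give the (S) aryl ether with inversion, as is usual for α-hydroxy esters, and this sets the future C2.

Step 4
Reactants: 5 methyl (2S)-2-(2-bromo-4-formylphenoxy)-3-[(triisopropylsilyl)oxy]propanoate
Product: 6 methyl (2S)-2-[2-bromo-4-(1,3-dioxolan-2-yl)phenoxy]-3-[(triisopropylsilyl)oxy]propanoate
Conditions: Me3SiOCH2CH2OSiMe3, Me3SiOTf (cat.), CH2Cl2, −78 to −20 °C; pyridine quench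
Reagents that add atoms: 1,2-bis(trimethylsilyloxy)ethane, C[Si](C)(C)OCCO[Si](C)(C)C
Why: Noyori acetalisation masks the aldehyde under aprotic, low-temperature conditions that should leave the silyl ether, the ester and the adjacent stereocentre untouched.

Step 5
Reactants: 6 methyl (2S)-2-[2-bromo-4-(1,3-dioxolan-2-yl)phenoxy]-3-[(triisopropylsilyl)oxy]propanoate
Product: 7 (2S)-2-[2-bromo-4-(1,3-dioxolan-2-yl)phenoxy]-N-methoxy-N-methyl-3-[(triisopropylsilyl)oxy]propanamide
Conditions: MeNH(OMe)·HCl, i-PrMgCl, THF, −20 to −10 °C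
Reagents that add atoms: N,O-dimethylhydroxylamine hydrochloride, CNOC.Cl
Why: Weinreb amide formation by aminolysis of the ester with the chloromagnesium amide made in situ, a weakly basic nucleophile that is routinely used on α-oxygenated and β-silyloxy esters without epimerisation or elimination, and at −20 °C the aryl bromide should not undergo exchange.

Step 6
Reactants: 8 4-bromo-2,6-dimethoxyphenol
Product: 9 5-bromo-1,3-dimethoxy-2-(methoxymethoxy)benzene
Conditions: MeOCH2Cl, i-Pr2NEt, CH2Cl2, 0 °C to rt
Reagents that add atoms: chloromethyl methyl ether, COCCl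
Why: Williamson-type O-alkylation of the hindered phenol with the reactive α-chloro ether gives the methoxymethyl acetal, which tolerates magnesium, hydride and hot carbonate base.

Step 7
Reactants: 9 5-bromo-1,3-dimethoxy-2-(methoxymethoxy)benzene; 7 (2S)-2-[2-bromo-4-(1,3-dioxolan-2-yl)phenoxy]-N-methoxy-N-methyl-3-[(triisopropylsilyl)oxy]propanamide
Product: 12 (2S)-2-[2-bromo-4-(1,3-dioxolan-2-yl)phenoxy]-1-[3,5-dimethoxy-4-(methoxymethoxy)phenyl]-3-[(triisopropylsilyl)oxy]propan-1-one, via aryl Grignard reagent 10 (not isolated), via magnesium-chelated tetrahedral adduct 11 (not isolated)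
Conditions: 9, Mg turnings, THF, 40 °C; then 7, THF, 0 °C; aq. NH4Cl
Reagents that add atoms: none
Why: In this Weinreb ketone synthesis the aryl Grignard reagent adds once to give a chelated adduct that collapses only on quench, so no tertiary alcohol should form, the magnesium reagent (unlike an aryllithium) should not exchange with the aryl bromide of 7, and the enolisable ketone appears only after work-up.

Step 8
Reactants: 12 (2S)-2-[2-bromo-4-(1,3-dioxolan-2-yl)phenoxy]-1-[3,5-dimethoxy-4-(methoxymethoxy)phenyl]-3-[(triisopropylsilyl)oxy]propan-1-one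
Product: 13 (1S,2S)-2-[2-bromo-4-(1,3-dioxolan-2-yl)phenoxy]-1-[3,5-dimethoxy-4-(methoxymethoxy)phenyl]-3-[(triisopropylsilyl)oxy]propan-1-ol (threo)
Conditions: LiBH(s-Bu)3, THF, −78 °C; aq. NH4Cl
Reagents that add atoms: none
Why: Felkin–Anh-controlled ketone reduction: with the C2–OAr bond anti to the incoming bulky hydride, which passes the C2 hydrogen and not the CH2OSi group, and with the weakly basic aryloxy and silyloxy oxygens disfavouring chelation, the (2S) ketone used promptly after step 7 should give the syn (threo) carbinol with the new C1 centre (S).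

Step 9
Reactants: 13 (1S,2S)-2-[2-bromo-4-(1,3-dioxolan-2-yl)phenoxy]-1-[3,5-dimethoxy-4-(methoxymethoxy)phenyl]-3-[(triisopropylsilyl)oxy]propan-1-ol
Product: 14 {[(2S,3S)-6-(1,3-dioxolan-2-yl)-3-[3,5-dimethoxy-4-(methoxymethoxy)phenyl]-2,3-dihydro-1,4-benzodioxin-2-yl]methoxy}tri(propan-2-yl)silane (trans)
Conditions: CuI (10 mol%), 3,4,7,8-tetramethyl-1,10-phenanthroline (20 mol%), Cs2CO3, toluene, 110 °C, argon
Reagents that add atoms: none
Why: Cs2CO3 deprotonates the C1 carbinol and the alkoxide binds monovalent copper held by the phenanthroline ligand; the ortho C–Br bond then adds oxidatively to give a trivalent copper aryl alkoxide in a seven-membered metallacycle, and C–O reductive elimination releases the ether and returns monovalent copper. The closest known reaction type is the Ullmann-type intramolecular O-arylation of 2-(2-halophenoxy)alkanols to 1,4-benzodioxanes with CuI and a phenanthroline, which is established for secondary alcohols. The one ring formed is the dioxane ring, closed as a six-membered ring by joining O4 to C4a, exo with respect to the C–Br bond that is broken and favoured by the ortho tether through O1. No stereocentre is created: C2 and C3 are carried over from 13, neither is a reacting atom and the C3–O bond is never broken, so the threo (1S,2S) carbinol maps onto the trans (2S,3S) ring. The step needs chemoselectivity for the benzylic oxygen over the primary one and for ring closure over intermolecular coupling or hydrodebromination; the first is secured by the bulky triisopropylsilyl ether, which blocks the primary oxygen and resists oxygen-to-oxygen silyl transfer, the second by the ortho placement of bromide and tether and by moderate dilution. Copper is preferred to palladium because a secondary benzylic alkoxide on palladium can lose a beta-hydride to give ketone 12 and the reduced arene.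

Step 10
Reactants: 14 {[(2S,3S)-6-(1,3-dioxolan-2-yl)-3-[3,5-dimethoxy-4-(methoxymethoxy)phenyl]-2,3-dihydro-1,4-benzodioxin-2-yl]methoxy}tri(propan-2-yl)silane
Product: 15 (2S,3S)-3-(4-hydroxy-3,5-dimethoxyphenyl)-2-(hydroxymethyl)-2,3-dihydro-1,4-benzodioxine-6-carbaldehyde
Conditions: 3 M aq. HCl, THF, 45 °C
Reagents that add atoms: water, O
Why: Acid-catalysed hydrolysis should remove the dioxolane, the aryl methoxymethyl acetal and the primary silyl ether in one operation, while the trans-benzodioxane, whose benzylic C3–O4 bond is deactivated toward ionisation by the adjacent C2–O1 oxygen and which is the thermodynamic diastereomer, should survive, and no enal is yet present to suffer under acid.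

Step 11
Reactants: 15 (2S,3S)-3-(4-hydroxy-3,5-dimethoxyphenyl)-2-(hydroxymethyl)-2,3-dihydro-1,4-benzodioxine-6-carbaldehyde
Product: 16 (2E)-3-[(2S,3S)-3-(4-hydroxy-3,5-dimethoxyphenyl)-2-(hydroxymethyl)-2,3-dihydro-1,4-benzodioxin-6-yl]prop-2-enal (CNP0211211.1)
Conditions: Ph3P=CHCHO (1.2 equiv), toluene/THF, 80 °C
Reagents that add atoms: (triphenyl-λ5-phosphanylidene)acetaldehyde, O=CC=P(c1ccccc1)(c1ccccc1)c1ccccc1
Why: Wittig reaction with the stabilised formyl ylide should give the (E)-enal, tolerates the free phenol and primary alcohol because the ylide is too weakly basic to deprotonate them, and a small excess of ylide limits a second olefination.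

**Compound list**
1 | methyl (4R)-2,2-dimethyl-1,3-dioxolane-4-carboxylate | COC(=O)[C@H]1COC(C)(C)O1 | starting material
2 | methyl (2R)-2,3-dihydroxypropanoate | COC(=O)[C@H](O)CO | intermediate
3 | methyl (2R)-2-hydroxy-3-[(triisopropylsilyl)oxy]propanoate | COC(=O)[C@H](O)CO[Si](C(C)C)(C(C)C)C(C)C | intermediate
4 | 3-bromo-4-hydroxybenzaldehyde | O=Cc1ccc(O)c(Br)c1 | starting material
5 | methyl (2S)-2-(2-bromo-4-formylphenoxy)-3-[(triisopropylsilyl)oxy]propanoate | COC(=O)[C@@H](Oc1ccc(C=O)cc1Br)CO[Si](C(C)C)(C(C)C)C(C)C | intermediate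
6 | methyl (2S)-2-[2-bromo-4-(1,3-dioxolan-2-yl)phenoxy]-3-[(triisopropylsilyl)oxy]propanoate | COC(=O)[C@@H](Oc1ccc(C2OCCO2)cc1Br)CO[Si](C(C)C)(C(C)C)C(C)C | intermediate
7 | (2S)-2-[2-bromo-4-(1,3-dioxolan-2-yl)phenoxy]-N-methoxy-N-methyl-3-[(triisopropylsilyl)oxy]propanamide | CON(C)C(=O)[C@@H](Oc1ccc(C2OCCO2)cc1Br)CO[Si](C(C)C)(C(C)C)C(C)C | intermediate
8 | 4-bromo-2,6-dimethoxyphenol | COc1cc(Br)cc(OC)c1O | starting material
9 | 5-bromo-1,3-dimethoxy-2-(methoxymethoxy)benzene | COCOc1c(OC)cc(Br)cc1OC | intermediate
10 | [3,5-dimethoxy-4-(methoxymethoxy)phenyl]magnesium bromide | COCOc1c(OC)cc([Mg]Br)cc1OC | intermediate (not isolated)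
11 | bromomagnesium (2S)-2-[2-bromo-4-(1,3-dioxolan-2-yl)phenoxy]-1-[3,5-dimethoxy-4-(methoxymethoxy)phenyl]-1-[methoxy(methyl)amino]-3-[(triisopropylsilyl)oxy]propan-1-olate (C1 configuration undefined, lost on collapse) | COCOc1c(OC)cc(cc1OC)C(O[Mg]Br)(N(C)OC)[C@@H](Oc1ccc(C2OCCO2)cc1Br)CO[Si](C(C)C)(C(C)C)C(C)C | intermediate (not isolated)
12 | (2S)-2-[2-bromo-4-(1,3-dioxolan-2-yl)phenoxy]-1-[3,5-dimethoxy-4-(methoxymethoxy)phenyl]-3-[(triisopropylsilyl)oxy]propan-1-one | COCOc1c(OC)cc(cc1OC)C(=O)[C@@H](Oc1ccc(C2OCCO2)cc1Br)CO[Si](C(C)C)(C(C)C)C(C)C | intermediate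
13 | (1S,2S)-2-[2-bromo-4-(1,3-dioxolan-2-yl)phenoxy]-1-[3,5-dimethoxy-4-(methoxymethoxy)phenyl]-3-[(triisopropylsilyl)oxy]propan-1-ol | COc1cc([C@H](O)[C@@H](Oc2ccc(C3OCCO3)cc2Br)CO[Si](C(C)C)(C(C)C)C(C)C)cc(OC)c1OCOC | intermediate
14 | {[(2S,3S)-6-(1,3-dioxolan-2-yl)-3-[3,5-dimethoxy-4-(methoxymethoxy)phenyl]-2,3-dihydro-1,4-benzodioxin-2-yl]methoxy}tri(propan-2-yl)silane | COc1cc([C@@H]2Oc3cc(C4OCCO4)ccc3O[C@H]2CO[Si](C(C)C)(C(C)C)C(C)C)cc(OC)c1OCOC | intermediate
15 | (2S,3S)-3-(4-hydroxy-3,5-dimethoxyphenyl)-2-(hydroxymethyl)-2,3-dihydro-1,4-benzodioxine-6-carbaldehyde | COc1cc([C@@H]2Oc3cc(C=O)ccc3O[C@H]2CO)cc(OC)c1O | intermediate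
16 | (2E)-3-[(2S,3S)-3-(4-hydroxy-3,5-dimethoxyphenyl)-2-(hydroxymethyl)-2,3-dihydro-1,4-benzodioxin-6-yl]prop-2-enal | COc1cc([C@@H]2Oc3cc(/C=C/C=O)ccc3O[C@H]2CO)cc(OC)c1O | target

**Step count and risks**

Total steps: 11. Longest linear sequence: 10 steps (steps 1 to 5 and 7 to 11; step 6 is a one-step branch).

Steps most likely to fail:

Step 9 (ring closure). The hindered benzylic caesium alkoxide may couple slowly, so that hydrodebromination of ring A, oxidation of the carbinol or silyl transfer to the alkoxide competes. Fallback: the same conversion is run in the palladium manifold, a Buchwald–Hartwig-type intramolecular etherification with Pd(OAc)2, rac-2-(di-tert-butylphosphino)-1,1'-binaphthyl and Cs2CO3 in toluene at 80 °C. Zerovalent palladium inserts into the C–Br bond, the alkoxide replaces bromide on divalent palladium, and the bulky electron-rich phosphine drives C–O reductive elimination ahead of beta-hydride loss. The fallback sets out from 13, comes back at 14 and passes through no new compound: none F0.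

Step 8 (ketone reduction). Facial selectivity may be poor if a lithium-chelated transition state competes with the Felkin–Anh one. Fallback: thermodynamic instead of kinetic control of the C3 configuration. The reduction mixture obtained from 12, that is 13 together with its erythro epimer (1R,2S)-2-[2-bromo-4-(1,3-dioxolan-2-yl)phenoxy]-1-[3,5-dimethoxy-4-(methoxymethoxy)phenyl]-3-[(triisopropylsilyl)oxy]propan-1-ol F1, is carried unseparated through the conditions of steps 9 and 10. Ring closure is stereospecific, so the erythro component gives the cis ether {[(2S,3R)-6-(1,3-dioxolan-2-yl)-3-[3,5-dimethoxy-4-(methoxymethoxy)phenyl]-2,3-dihydro-1,4-benzodioxin-2-yl]methoxy}tri(propan-2-yl)silane F2 and then the cis phenol aldehyde (2S,3R)-3-(4-hydroxy-3,5-dimethoxyphenyl)-2-(hydroxymethyl)-2,3-dihydro-1,4-benzodioxine-6-carbaldehyde F3. Treatment of the mixture with K2CO3 in DMF at about 50 °C should open the cis isomer at C3–O4 from the syringyl phenoxide to the para-quinone methide 4-[(2R)-2-(4-formyl-2-hydroxyphenoxy)-3-hydroxypropylidene]-2,6-dimethoxycyclohexa-2,5-dien-1-one F4, to which the ring A phenoxide adds back reversibly. This known base-mediated cis-to-trans equilibration of 3-(4-hydroxyaryl)-1,4-benzodioxanes should funnel the material to the diequatorial trans isomer, and C2 is not touched. The fallback sets out from 12 and comes back at 15.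

Step 11 (enal formation). The product enal can undergo a second olefination to a dienal, and the para-alkoxy aldehyde is a sluggish partner for the weakly nucleophilic formyl ylide. Fallback: a redox sequence through an ester that cannot react further. Aldehyde 15 with Ph3P=CHCO2Me (toluene, 60 °C) should give methyl (2E)-3-[(2S,3S)-3-(4-hydroxy-3,5-dimethoxyphenyl)-2-(hydroxymethyl)-2,3-dihydro-1,4-benzodioxin-6-yl]prop-2-enoate F5. Reduction with excess i-Bu2AlH (THF/CH2Cl2, −78 °C) should give (2E)-3-[(2S,3S)-3-(4-hydroxy-3,5-dimethoxyphenyl)-2-(hydroxymethyl)-2,3-dihydro-1,4-benzodioxin-6-yl]prop-2-en-1-ol F6. Activated MnO2 (EtOAc, rt) should then oxidise only the allylic alcohol. The fallback sets out from 15 and comes back at 16.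

**Further compounds**
F0 | step 9 | none | none
F1 | step 8 | (1R,2S)-2-[2-bromo-4-(1,3-dioxolan-2-yl)phenoxy]-1-[3,5-dimethoxy-4-(methoxymethoxy)phenyl]-3-[(triisopropylsilyl)oxy]propan-1-ol | COc1cc([C@@H](O)[C@@H](Oc2ccc(C3OCCO3)cc2Br)CO[Si](C(C)C)(C(C)C)C(C)C)cc(OC)c1OCOC
F2 | step 8 | {[(2S,3R)-6-(1,3-dioxolan-2-yl)-3-[3,5-dimethoxy-4-(methoxymethoxy)phenyl]-2,3-dihydro-1,4-benzodioxin-2-yl]methoxy}tri(propan-2-yl)silane | COc1cc([C@H]2Oc3cc(C4OCCO4)ccc3O[C@H]2CO[Si](C(C)C)(C(C)C)C(C)C)cc(OC)c1OCOC
F3 | step 8 | (2S,3R)-3-(4-hydroxy-3,5-dimethoxyphenyl)-2-(hydroxymethyl)-2,3-dihydro-1,4-benzodioxine-6-carbaldehyde | COc1cc([C@H]2Oc3cc(C=O)ccc3O[C@H]2CO)cc(OC)c1O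
F4 | step 8 | 4-[(2R)-2-(4-formyl-2-hydroxyphenoxy)-3-hydroxypropylidene]-2,6-dimethoxycyclohexa-2,5-dien-1-one | O=C1C(OC)=CC(=C[C@H](CO)Oc2ccc(C=O)cc2O)C=C1OC
F5 | step 11 | methyl (2E)-3-[(2S,3S)-3-(4-hydroxy-3,5-dimethoxyphenyl)-2-(hydroxymethyl)-2,3-dihydro-1,4-benzodioxin-6-yl]prop-2-enoate | COc1cc([C@@H]2Oc3cc(/C=C/C(=O)OC)ccc3O[C@H]2CO)cc(OC)c1O
F6 | step 11 | (2E)-3-[(2S,3S)-3-(4-hydroxy-3,5-dimethoxyphenyl)-2-(hydroxymethyl)-2,3-dihydro-1,4-benzodioxin-6-yl]prop-2-en-1-ol | COc1cc([C@@H]2Oc3cc(/C=C/CO)ccc3O[C@H]2CO)cc(OC)c1O
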